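The data are calculated from invented constants, noise included.

**Late product.** Product at 30.0 min stood at 67.9% of the charge on Saturday and 69.7% on Sunday, although Sunday's reagent charge was 1.55 times Saturday's.

common to all: starting material 0.20 M

|  | reagent | catalyst | remark |
|---|---|---|---|
| Saturday's | 0.84 M | 1 mM | run made earlier |
| Sunday's | 1.3 M | 1 mM | run made earlier |
| flask | 0.600 M | 1.0 mM |  |

| Saturday's: time / min | Saturday's: product / % | Sunday's: time / min | Sunday's: product / % |
|---|---|---|---|
| 5.00 | 10.5 | 2.50 | 4.8 |
| 10.0 | 26.4 | 4.00 | 9.6 |
| 15.0 | 39.2 | 8.00 | 22.4 |
| 20.0 | 50.6 | 12.0 | 34.5 |
| 25.0 | 59.8 | 20.0 | 53.4 |
| 30.0 | 67.9 | 30.0 | 69.7 |

(each reading ± 0.3 percentage points)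

1. apparent order in catalyst when 10% of the starting material are converted (percent change of the rate of making product for one percent more catalyst charged)
2. apparent order in reagent when 10% of the starting material are converted (percent change of the rate of making product for one percent more reagent charged)
3. factor on the rate of making product when 10% of the starting material are converted if catalyst is charged twice over

- no earlier run changes the charge of catalyst; that part of a forecast is a guess
- what has left starting material counts as converted, also if it is not yet product

**Slope against lag.** I plotted the logarithm of the fraction missing from product, and the late slopes were 0.0426 /min on Saturday and 0.0428 /min on Sunday, which looked like no order in reagent, but the lags of those lines were 3.31 min and 1.96 min, which looked like a first order.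

**Counting lifetimes.** I took two steps in series: the slope belonged to the loss of starting material, and the lag to the wait of an intermediate used up by reagent in a pseudo-first-order step. Scaling Saturday's lag by the charges gave 2.14 min for Sunday, beside the 1.96 min read there. For the flask the same scaling gave 4.64 min, the waiting time, meaning the lifetime of the intermediate at the flask's reagent charge. Conversion reached 10% after 2.47 min, which was 0.533 lifetimes, so fewer than one had passed. While little starting material has gone, the order in reagent is that count divided by the excess of its exponential over unity, which gave me 0.757. No run varied the catalyst, so I had no reckoning for it.

**The forecast.** The forecast gave 0.71 in reagent, lower than mine, with 0.71 in catalyst and a factor of 1.52, and of the catalyst it said: “I take the middle case”.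

**The flask.** The flask gave 0.73 in reagent, 0.62 in catalyst and a factor of 1.52, each within the forecast's margin.

    reagent + catalyst + intermediate → catalyst + product (k = 17.0 /M²/s)
    starting material + catalyst → catalyst + intermediate (k = 1.80 /M/s)
    2 catalyst ⇌ resting dimer, settled at all times (K = 1900 /M)

**Half-lives.** My waiting time of 4.64 min, lengthened for the 74% of the reagent charge left in the flask at 40.0 min and then turned from a lifetime into a half-life, meant 4.35 min for the intermediate, and the flask's value then was 3.8 min, shorter than the 16 min of starting material. At that time the flask made intermediate at 0.801 of the rate at which it used it up, and intermediate stood at 5.31% of the charge.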